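The numbering used here: C1 is the prenyl-bearing bridgehead, C2(OMe)=C3(COPh)–C4(=O), C5 the other bridgehead, C6H2–C7H(prenyl)–C8Me2, C9 the bridging ketone. Everything rests on a hidden repeat: the C5 side chain and the ring segment C6–C7–C8 are two copies of one lavandulyl unit of the same configuration. The precursor is a monocyclic dearomatised benzoylphloroglucinol dimethyl ether (ring B) whose C5 carries two identical (S)-lavandulol-derived chains and is not yet stereogenic. Biomimetic protonation of one isopropenyl group and capture of the C8 cation by enol ether carbon C1 closes ring A (C5–C6–C7–C8–C1–C9) last, desymmetrises C5 and sets C1 and C5 from C7, giving the target directly.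

Key step: step 10

Remarks on the chemistry:
- The same atom numbers are used for the monocyclic precursors. The side chain on C5 is C10H2–C11H(prenyl)–C12(Me)=CH2.
- The chain stereocentre is 2S in lavandulol and becomes 2R by name once CH2 is bound to carbon. Only the CIP priorities change, not the geometry.
- Enolised polycarbonyl compounds 12–16 are written as one tautomer. Conjugate bases formed by simple deprotonation are not numbered separately.

Step 1
Reactants: 1 (S)-4-benzyl-1,3-oxazolidin-2-one; 2 3-methylbut-2-enoyl chloride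
Product: 3 (S)-4-benzyl-3-(3-methylbut-2-enoyl)-1,3-oxazolidin-2-one
Conditions: n-BuLi, THF, −78 °C; then 2, −78 → 0 °C
Reagents that add atoms: none
Why: N-acylation of the lithiated oxazolidinone by the acid chloride should give the imide, and no stereocentre is formed.

Step 2
Reactants: 3 (S)-4-benzyl-3-(3-methylbut-2-enoyl)-1,3-oxazolidin-2-one; 4 prenyl bromide (1-bromo-3-methylbut-2-ene)
Product: 5 (S)-4-benzyl-3-[(2S)-5-methyl-2-(prop-1-en-2-yl)hex-4-enoyl]-1,3-oxazolidin-2-one
Conditions: NaN(SiMe3)2, THF, −78 °C; then 4, −78 → −40 °C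
Reagents that add atoms: none
Why: Deconjugative Evans alkylation, in which γ-deprotonation gives the chelated Z-dienolate that is alkylated at the α-carbon on the face opposite the benzyl group, should set the 2S centre that becomes both C7 and C11 of the target.

Step 3
Reactants: 5 (S)-4-benzyl-3-[(2S)-5-methyl-2-(prop-1-en-2-yl)hex-4-enoyl]-1,3-oxazolidin-2-one
Product: 6 (S)-lavandulol, (2S)-5-methyl-2-(prop-1-en-2-yl)hex-4-en-1-ol
Conditions: LiBH4, H2O (1 equiv), Et2O, 0 °C
Reagents that add atoms: none
Why: Reductive cleavage of the imide by LiBH4 should give the primary alcohol and release the auxiliary without touching the stereocentre or the alkenes.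

Step 4
Reactants: 6 (S)-lavandulol
Product: 7 (S)-lavandulyl triflate, (2S)-5-methyl-2-(prop-1-en-2-yl)hex-4-en-1-yl trifluoromethanesulfonate
Conditions: Tf2O, 2,6-lutidine, CH2Cl2, −78 °C; used crude at once
Reagents that add atoms: trifluoromethanesulfonic anhydride, O=S(=O)(OS(=O)(=O)C(F)(F)F)C(F)(F)F
Why: O-sulfonylation of the primary alcohol at low temperature should give an electrophile reactive enough for C-alkylation at a hindered carbon, and the stereocentre is not involved.

Step 5
Reactants: 8 methyl 2,4,6-trihydroxybenzoate; 9 benzoyl chloride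
Product: 10 methyl 3-benzoyl-2,4,6-trihydroxybenzoate
Conditions: AlCl3, PhNO2, 60 °C
Reagents that add atoms: none
Why: Friedel–Crafts C-acylation at one of the two equivalent free ring positions should stop after one benzoyl group, which deactivates the ring, while the ester blocks the future C1.

Step 6
Reactants: 10 methyl 3-benzoyl-2,4,6-trihydroxybenzoate; 7 (S)-lavandulyl triflate (two equivalents enter the product)
Product: 12 methyl 5-benzoyl-2,4,6-trioxo-3,3-bis[(2R)-5-methyl-2-(prop-1-en-2-yl)hex-4-enyl]cyclohexane-1-carboxylate (dienol form), via mono-C-alkylated phenol 11 (not isolated)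
Conditions: LiN(SiMe3)2 (3.0 equiv), THF, 0 °C; 7 (1.1 equiv), −78 → 0 °C; LiN(SiMe3)2 (1.1 equiv); 7 (1.2 equiv), 0 °C → rt; 1 M HCl work-up
Reagents that add atoms: none
Why: Alkylative dearomatisation, in which the lithium phenoxide is C-alkylated (SN2) at C5, the only unsubstituted ring carbon, then deprotonated and alkylated there again, should place two identical chains on C5, which is therefore not a stereocentre.

Step 7
Reactants: 12 methyl 5-benzoyl-2,4,6-trioxo-3,3-bis[(2R)-5-methyl-2-(prop-1-en-2-yl)hex-4-enyl]cyclohexane-1-carboxylate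
Product: 13 2-benzoyl-6,6-bis[(2R)-5-methyl-2-(prop-1-en-2-yl)hex-4-enyl]cyclohexane-1,3,5-trione (dienol form)
Conditions: LiCl, DMSO/H2O, 120 °C
Reagents that add atoms: none
Why: Krapcho dealkoxycarbonylation of the vinylogous β-keto ester (chloride attacks the ester methyl and the carboxylate loses CO2) should free C1–H under non-acidic conditions that leave all alkenes alone.

Step 8
Reactants: 13 2-benzoyl-6,6-bis[(2R)-5-methyl-2-(prop-1-en-2-yl)hex-4-enyl]cyclohexane-1,3,5-trione; 4 prenyl bromide
Product: 14 2-benzoyl-4-(3-methylbut-2-enyl)-6,6-bis[(2R)-5-methyl-2-(prop-1-en-2-yl)hex-4-enyl]cyclohexane-1,3,5-trione (dienol form)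
Conditions: NaOMe, MeOH, 0 °C → rt
Reagents that add atoms: none
Why: C-alkylation of the trione enolate in a protic medium should take place at C1, the only nucleophilic ring carbon that carries hydrogen, as in classical C-prenylations of acylphloroglucinol-derived triones, and no stereocentre is formed.

Step 9
Reactants: 14 2-benzoyl-4-(3-methylbut-2-enyl)-6,6-bis[(2R)-5-methyl-2-(prop-1-en-2-yl)hex-4-enyl]cyclohexane-1,3,5-trione
Product: 16 2-benzoyl-3,5-dimethoxy-4-(3-methylbut-2-enyl)-6,6-bis[(2R)-5-methyl-2-(prop-1-en-2-yl)hex-4-enyl]cyclohexa-2,4-dien-1-one, via C9 mono-methyl ether 15 (not isolated)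
Conditions: (trimethylsilyl)diazomethane (excess), iPr2NEt, MeCN/MeOH, 0 °C → rt
Reagents that add atoms: (trimethylsilyl)diazomethane, C[Si](C)(C)C=[N+]=[N-]
Why: O-methylation of acidic enols by the diazoalkane should first take the free vinylogous-acid hydroxyl at C9 and then the chelated enol at O2, which is less hindered than O4 beside the quaternary C5, leaving the C4 dienone with methoxy groups on C2 and C9.

Step 10
Reactants: 16 2-benzoyl-3,5-dimethoxy-4-(3-methylbut-2-enyl)-6,6-bis[(2R)-5-methyl-2-(prop-1-en-2-yl)hex-4-enyl]cyclohexa-2,4-dien-1-one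
Product: 18 target (1R,5R,7R)-3-benzoyl-2-methoxy-8,8-dimethyl-1,7-bis(3-methylbut-2-enyl)-5-[(2R)-5-methyl-2-(prop-1-en-2-yl)hex-4-enyl]bicyclo[3.3.1]non-2-ene-4,9-dione, via oxocarbenium formate 17 (not isolated)
Conditions: HCO2H (98%), rt, argon, stopped as soon as 16 is consumed
Reagents that add atoms: none
Why: Formic acid should protonate the terminal CH2 of one isopropenyl group (Markovnikov), the developing tertiary C8 cation being captured by enol ether carbon C1, after which oxocarbenium 17 loses its O-methyl group to formate and unveils the C9 ketone while the C2 methyl ether stays. The closest known reaction type is the biomimetic Brønsted acid-mediated cation–olefin cyclisation onto a methyl enol ether that forges the C1–C8 bond between two quaternary carbons in type B polyprenylated acylphloroglucinols. Ring A (C5–C6–C7–C8–C1–C9) closes through a chair, 6-exo-trig with respect to the protonated isopropenyl group and 6-(enol-endo) with respect to the C1=C9 enol ether. The existing C7 stereocentre controls the outcome, because only the chain on the ring face that lets the C7 prenyl group sit equatorial (exo) reacts, which fixes C1 and C5 as 1R,5R and leaves the other, identical chain as the C5 lavandulyl substituent. The step needs attack by C1 rather than by C3 or O4, which the benzoyl deactivation of C3 and the reversibility of O-alkylation in formic acid should secure. It also needs the second isopropenyl group and the three prenyl groups to survive, which rests on the faster, nucleophile-assisted protonation of the one alkene that has the enol ether within reach.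

Compound list
1 | (S)-4-benzyl-1,3-oxazolidin-2-one | O=C1OC[C@H](Cc2ccccc2)N1 | starting material
2 | 3-methylbut-2-enoyl chloride | CC(C)=CC(Cl)=O | starting material
3 | (S)-4-benzyl-3-(3-methylbut-2-enoyl)-1,3-oxazolidin-2-one | CC(C)=CC(=O)N1C(=O)OC[C@@H]1Cc1ccccc1 | intermediate
4 | prenyl bromide (1-bromo-3-methylbut-2-ene) | CC(C)=CCBr | starting material
5 | (S)-4-benzyl-3-[(2S)-5-methyl-2-(prop-1-en-2-yl)hex-4-enoyl]-1,3-oxazolidin-2-one | C=C(C)[C@H](CC=C(C)C)C(=O)N1C(=O)OC[C@@H]1Cc1ccccc1 | intermediate
6 | (S)-lavandulol, (2S)-5-methyl-2-(prop-1-en-2-yl)hex-4-en-1-ol | C=C(C)[C@H](CC=C(C)C)CO | intermediate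
7 | (S)-lavandulyl triflate | C=C(C)[C@H](CC=C(C)C)COS(=O)(=O)C(F)(F)F | intermediate
8 | methyl 2,4,6-trihydroxybenzoate | COC(=O)c1c(O)cc(O)cc1O | starting material
9 | benzoyl chloride | O=C(Cl)c1ccccc1 | starting material
10 | methyl 3-benzoyl-2,4,6-trihydroxybenzoate | COC(=O)c1c(O)cc(O)c(C(=O)c2ccccc2)c1O | intermediate
11 | methyl 3-benzoyl-2,4,6-trihydroxy-5-[(2R)-5-methyl-2-(prop-1-en-2-yl)hex-4-enyl]benzoate (formed in the flask) | C=C(C)[C@H](CC=C(C)C)Cc1c(O)c(C(=O)OC)c(O)c(C(=O)c2ccccc2)c1O | intermediate
12 | methyl 5-benzoyl-2,4,6-trioxo-3,3-bis[(2R)-5-methyl-2-(prop-1-en-2-yl)hex-4-enyl]cyclohexane-1-carboxylate, dienol form (C5 bis-chain, C3 benzoyl, C1 ester) | C=C(C)[C@H](CC=C(C)C)CC1(C[C@@H](CC=C(C)C)C(C)=C)C(=O)C(C(=O)c2ccccc2)=C(O)C(C(=O)OC)=C1O | intermediate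
13 | 2-benzoyl-6,6-bis[(2R)-5-methyl-2-(prop-1-en-2-yl)hex-4-enyl]cyclohexane-1,3,5-trione, dienol form (C1–H) | C=C(C)[C@H](CC=C(C)C)CC1(C[C@@H](CC=C(C)C)C(C)=C)C(=O)C(C(=O)c2ccccc2)=C(O)C=C1O | intermediate
14 | 2-benzoyl-4-(3-methylbut-2-enyl)-6,6-bis[(2R)-5-methyl-2-(prop-1-en-2-yl)hex-4-enyl]cyclohexane-1,3,5-trione, dienol form (C1 prenyl) | C=C(C)[C@H](CC=C(C)C)CC1(C[C@@H](CC=C(C)C)C(C)=C)C(=O)C(C(=O)c2ccccc2)=C(O)C(CC=C(C)C)=C1O | intermediate
15 | 2-benzoyl-3-hydroxy-5-methoxy-4-(3-methylbut-2-enyl)-6,6-bis[(2R)-5-methyl-2-(prop-1-en-2-yl)hex-4-enyl]cyclohexa-2,4-dien-1-one (C9 methyl ether, formed in the flask) | C=C(C)[C@H](CC=C(C)C)CC1(C[C@@H](CC=C(C)C)C(C)=C)C(=O)C(C(=O)c2ccccc2)=C(O)C(CC=C(C)C)=C1OC | intermediate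
16 | 2-benzoyl-3,5-dimethoxy-4-(3-methylbut-2-enyl)-6,6-bis[(2R)-5-methyl-2-(prop-1-en-2-yl)hex-4-enyl]cyclohexa-2,4-dien-1-one (C2 and C9 methyl ethers, C4 ketone) | C=C(C)[C@H](CC=C(C)C)CC1(C[C@@H](CC=C(C)C)C(C)=C)C(=O)C(C(=O)c2ccccc2)=C(OC)C(CC=C(C)C)=C1OC | intermediate
17 | C9 O-methyl oxocarbenium formate of the bicyclic product (formed in the flask) | C=C(C)[C@H](CC=C(C)C)C[C@@]12C[C@@H](CC=C(C)C)C(C)(C)[C@@](CC=C(C)C)(C1=[O+]C)C(OC)=C(C(=O)c1ccccc1)C2=O.[O-]C=O | intermediate
18 | (1R,5R,7R)-3-benzoyl-2-methoxy-8,8-dimethyl-1,7-bis(3-methylbut-2-enyl)-5-[(2R)-5-methyl-2-(prop-1-en-2-yl)hex-4-enyl]bicyclo[3.3.1]non-2-ene-4,9-dione (numbering of the remark) | C=C(C)[C@H](CC=C(C)C)C[C@@]12C[C@@H](CC=C(C)C)C(C)(C)[C@@](CC=C(C)C)(C1=O)C(OC)=C(C(=O)c1ccccc1)C2=O | target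

Total step count: 10. Longest linear sequence: 9 steps (steps 1–4, then 6–10; step 5 is a one-step side branch).

Steps most likely to fail

1. Step 10. Protonation may not stay with the chain that closes ring A. The second isopropenyl group (before or after ring closure) or a prenyl group may be protonated as well. This can be followed by O-cyclisation onto the C4 carbonyl oxygen with loss of a methyl group, by a 1,2-hydride shift at C7 or C11, or by cyclisation of a lavandulyl 1,5-diene. The two diastereotopic chains may also be discriminated poorly. Fallback: a soft metal electrophile replaces the proton. Setting out from 16, Hg(O2CCF3)2 in MeNO2/CH2Cl2 at −20 °C, then aqueous NaCl/NaHCO3, should give the C8 chloromercuriomethyl analogue of 18 (both C8 epimers) F1. Divalent mercury adds fastest to 1,1-disubstituted alkenes, does so reversibly, and is consumed only where C1 is within reach, so no free cation arises. Reductive demercuration with NaBH4 in aqueous NaOH/THF at 0 °C, run concentrated to outpace 5-exo cyclisation of the transient primary radical, would turn CH2HgCl into the second C8 methyl group and come back to the route at 18.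

2. Step 6. O-alkylation of the phenoxide, E2 loss of triflic acid from the β-branched triflate, and stalling of the second alkylation at the already substituted C5 may all compete. Fallback: the quaternary carbon is made on a malonate and ring B is built around it by Claisen chemistry. Setting out from 7, double alkylation of dimethyl malonate (NaH, THF/DMF, 0 → 50 °C) should give dimethyl 2,2-bis[(2R)-5-methyl-2-(prop-1-en-2-yl)hex-4-enyl]propanedioate F2. Acylation of the dilithium dianion of 1-phenylbutane-1,3-dione (LiN(iPr)2, THF, −78 → 0 °C; 1 M HCl work-up) at its terminal carbon by one ester group would give methyl 3,5,7-trioxo-7-phenyl-2,2-bis[(2R)-5-methyl-2-(prop-1-en-2-yl)hex-4-enyl]heptanoate F3. Claisen cyclisation with NaOMe in MeOH, in which the benzoyl-bearing carbon is acylated by the remaining ester, closes ring B and comes back to the route at 13, so that steps 5 and 7 are no longer needed.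

3. Step 9. Methylation may go to the wrong enol oxygen (O4 or the benzoyl oxygen in place of O2) or stop at the chelated hydroxyl, which would carry a wrong methyl ether pattern into the ring closure. Fallback: the order of O-methylation and ring closure is reversed. Setting out from 14, one equivalent of (trimethylsilyl)diazomethane stops at the mono ether 15, which is isolated and cyclised under the conditions of step 10 to the O-unmethylated bicyclic enol of 18 F4. Methylation of F4 with (trimethylsilyl)diazomethane should give 18 together with the 4-O-methyl regioisomer of 18 F5. F5 is separated and recycled to F4 with LiCl in DMSO at 120 °C. The fallback comes back to the route at 18.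

Further compounds
F1 | step 10 | (1R,5R,7R)-3-benzoyl-8-(chloromercuriomethyl)-2-methoxy-8-methyl-1,7-bis(3-methylbut-2-enyl)-5-[(2R)-5-methyl-2-(prop-1-en-2-yl)hex-4-enyl]bicyclo[3.3.1]non-2-ene-4,9-dione (C8 epimers) | C=C(C)[C@H](CC=C(C)C)C[C@@]12C[C@@H](CC=C(C)C)C(C)(C[Hg]Cl)[C@@](CC=C(C)C)(C1=O)C(OC)=C(C(=O)c1ccccc1)C2=O
F2 | step 6 | dimethyl 2,2-bis[(2R)-5-methyl-2-(prop-1-en-2-yl)hex-4-enyl]propanedioate | C=C(C)[C@H](CC=C(C)C)CC(C[C@@H](CC=C(C)C)C(C)=C)(C(=O)OC)C(=O)OC
F3 | step 6 | methyl 3,5,7-trioxo-7-phenyl-2,2-bis[(2R)-5-methyl-2-(prop-1-en-2-yl)hex-4-enyl]heptanoate | C=C(C)[C@H](CC=C(C)C)CC(C[C@@H](CC=C(C)C)C(C)=C)(C(=O)OC)C(=O)CC(=O)CC(=O)c1ccccc1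
F4 | step 9 | (1R,5R,7R)-3-benzoyl-2-hydroxy-8,8-dimethyl-1,7-bis(3-methylbut-2-enyl)-5-[(2R)-5-methyl-2-(prop-1-en-2-yl)hex-4-enyl]bicyclo[3.3.1]non-2-ene-4,9-dione (one enol tautomer) | C=C(C)[C@H](CC=C(C)C)C[C@@]12C[C@@H](CC=C(C)C)C(C)(C)[C@@](CC=C(C)C)(C1=O)C(O)=C(C(=O)c1ccccc1)C2=O
F5 | step 9 | (1S,5S,7R)-3-benzoyl-4-methoxy-8,8-dimethyl-1,7-bis(3-methylbut-2-enyl)-5-[(2R)-5-methyl-2-(prop-1-en-2-yl)hex-4-enyl]bicyclo[3.3.1]non-3-ene-2,9-dione | C=C(C)[C@H](CC=C(C)C)C[C@@]12C[C@@H](CC=C(C)C)C(C)(C)[C@@](CC=C(C)C)(C1=O)C(=O)C(C(=O)c1ccccc1)=C2OC
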